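**Conventions.** Prenyl = 3‑methylbut‑2‑en‑1‑yl; MOM = methoxymethyl; TIPS = tri(propan‑2‑yl)silyl. Flavanone numbering: O1, C2, C3, C4, C4a, C5–C8, C8a for rings C and A, C1'–C6' for ring B.

## The problem

Target **19** is a (2S)‑flavanone. Its pyranone ring C (O1, C2, C3, C4, C4a, C8a) is fused to a phloroglucinol‑type ring A (5,7‑dihydroxy, 6‑prenyl) and carries a catechol ring B (3',4'‑dihydroxy, 5'‑prenyl) at C2. C2 is the only stereocentre, so nothing in the molecule can control it and its configuration has to come from a reagent or catalyst. C2 is also fragile: the C2–O1 bond lies beta to the C4 carbonyl, so base or hot acid opens ring C reversibly and re‑closes it as the racemate. Both prenyl groups sit next to phenolic oxygens. Strong acid adds those oxygens across the alkenes to give dimethylchromans, and hydrogenation or peracids destroy the alkenes, so late steps must be mild and non‑reductive. The prenyl group of ring A must end at C6 and not C8, a distinction that ring closures of trioxygenated open‑chain precursors usually fail to make. The feature that opens a short route is that ring C is a two‑carbon unit C3–C4 inserted between the O1‑bound benzylic carbon C2 and C4a. Removing C3–C4 leaves an aryl ether of 4‑prenylphloroglucinol that is mirror‑symmetric about the O1–C8a···C6 axis. Its two ortho carbons are therefore identical, each lies ortho, ortho and para to three oxygens, and closure at either gives the 6‑prenyl skeleton.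

## Retrosynthesis

**19 to 17 (no skeletal bond cut).** The four phenols are masked as MOM ethers and the C4 carbonyl as its diethyl ketal, which gives **17**. Acetal protection is preferred to silyl ethers, whose fluoride removal is basic and opens ring C and which donate less into ring A. It is preferred to benzyl ethers because hydrogenolysis would reduce the prenyl alkenes. The ketal is simply the form in which the annulation delivers C4. The forward step is one acidic operation that passes through ketone **18**; it must leave C2 and both prenyl groups untouched.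

**17 to 15 + 16 (cut C2–C3 and C4–C4a).** Removing C3–C4 as ketene diethyl acetal **16** leaves the racemic alpha‑acetoxy ether **15**, in which rings A and B are joined only through an acetal carbon.
- Cutting O1–C2 alone would lead back to the open‑chain enone, whose closure is the very equilibrium that racemises C2.
- Cutting C2–C1' would need a preformed 6‑prenyl pyranone ring and a metalated ring B, which is a longer route.
- Cutting C4–C4a alone would need a strongly acidic acylation that neither the prenyl groups nor the beta‑aryloxy carbonyl would survive.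
- The two‑bond cut removes ring C and the stereocentre in one move and makes the stereochemistry of **15** irrelevant, because ionisation flattens C2.

The forward reaction asks for three things: a chiral counteranion that controls the face of attack on the oxocarbenium ion, ring closure onto ring A that is faster than loss of an alkyl group from the C4 cation, and MOM acetals and prenyl alkenes that stay out of the reaction. An O‑ethyl ketene acetal is chosen over an O‑silyl one for the second reason: a silyl group would be shed faster than ring A could attack.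

**15 to 13 (C2 from acetal to ester level).** Hydride addition to aryl ester **13** gives the aluminium hemiacetal **14**, which is acetylated in the same flask. This is preferred to assembling the acetal from aldehyde **11** and phenol **7**, because an aryloxy hemiacetal does not accumulate at equilibrium, whereas reduction of the ester forms it irreversibly as its aluminium salt. **13** is achiral and stable. The forward step must stop at the hemiacetal oxidation level.

**13 to 12 + 7 (ester C–O bond).** This is the convergent cut. It separates ring B acid **12** from the symmetric ring A phenol **7**, each a trisubstituted benzene. Only a mild esterification of a phenol is asked for.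

**12 to 8 (ring B).** Acid **12** comes from aldehyde **11** by oxidation. The prenyl group of **11** is attached by cross‑coupling at the C–Br bond of **10**. The MOM ethers of **10** come from catechol **9**, and **9** from 5‑bromovanillin **8** by demethylation. The bromine of **8** already marks C5', so no regiochemical decision is needed on ring B.

**7 to 1 (ring A).** Phenol **7** is unmasked from silyl ether **6**. The prenyl group of **6** is placed between the two MOM ethers of **3** by directed lithiation (aryllithium **5**) and alkylation with prenyl bromide **4**. The TIPS group of **3** holds the place of the future O1 and does not direct lithiation. **3** comes from bis‑ether **2**, and **2** from phloroglucinol **1**. The price is one statistical protection; everything after it is regiochemically unambiguous.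

## Roads not taken

**Alternative 1:** The two Ar–CH2 bonds of the prenyl groups (C6–CH2 and C5'–CH2) are cut. The precursor is the bis(2‑methylbut‑3‑en‑2‑yl) ether **A1** of a preformed (S)‑flavanone. Heating it in a high‑boiling aromatic amine shifts both allyl units from oxygen to the ortho carbons and gives the 7,3'‑bis‑MOM flavanone **A2**.
- Merits: the acid‑sensitive prenyl groups appear only at the end, both enter in one operation, and the aromatic Claisen rearrangement of tertiary allyl aryl ethers is dependable chemistry. In that respect this road is safer than the chosen one, whose key step is untested.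
- Weak points: the rearrangement builds neither the flavanone core nor C2, so an enantioselective flavanone synthesis is still needed first. The four phenols must be differentiated two by two, with a tertiary allyl group on the hydrogen‑bonded, least reactive 5‑OH. The hot basic medium is exactly what opens ring C by retro‑oxa‑Michael reaction, and the rearranged product carries the free 5‑OH that makes this easier.
- Comparison: the chosen plan answers with a stereocentre that is made late, at low temperature, in the same step that makes ring C, and with ring A regiochemistry settled by symmetry instead of by selective etherification.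

**Alternative 2:** The C2–C3 bond is cut. The precursor is the aryl diazomethyl ketone **A3**, whose C8a oxygen carries the ring B benzyl group. A chiral dirhodium tetracarboxylate would generate the C3 carbene, which inserts into one of the two enantiotopic benzylic C–H bonds and gives the tetrakis(tert‑butyldimethylsilyl) flavanone **A4**.
- Merits: the precursor is achiral and stable, the conditions are neutral, the ketone is formed directly, and ring C and C2 arise together. Where both plans rest on an unproven enantioselective step, this one avoids acid altogether and needs no ketal hydrolysis.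
- Weak points: the carbene sits five atoms from the ether oxygen, so attack of that oxygen on the carbene followed by benzyl shift should compete strongly with a six‑membered C–H insertion. Two trisubstituted alkenes invite cyclopropanation. Carbenes that bear only an acyl group are the least selective class. Fluoride removal of four silyl ethers is basic and threatens C2.
- Comparison: in the chosen plan the reactive intermediate is a cation that is offered a far better nucleophile than any alkene or ether in the substrate, so the prenyl groups remain spectators.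

**Alternative 3:** Three bonds of ring A are cut (C5–C6, C7–C8 and C4a–C5). The precursors are the (S)‑dihydropyranone diazoketone **A5** and the prenyl‑substituted siloxyalkyne **A6**. Irradiation triggers Wolff rearrangement, [2+2] addition of the alkyne, four‑electron ring opening and six‑electron ring closure, and gives the 5‑hydroxy‑7‑silyloxy flavanone **A7**.
- Merits: C2 would be set early by an established asymmetric hetero‑Diels–Alder reaction of the ring B aldehyde. The 6‑prenyl regiochemistry is written into the alkyne, and the 5‑ and 7‑oxygens emerge differentiated. On certainty of the stereocentre and on regiochemical proof this road is better.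
- Weak points: length and fragility. The 6‑acyl dihydropyranone and its diazoketone need a custom diene and several steps. The skipped enyne of **A6** is awkward to make. The enone chromophore and the alkenes are exposed to light, and the thermal stages put the beta‑oxygenated ketone at risk of ring opening.
- Comparison: the chosen plan needs twelve steps in all from four bulk chemicals and builds both halves from simple benzenes.

Key step: step 11

## Route

The imidodiphosphorimidate acid is used as the enantiomer that directs the ketene acetal to the Si face of C2.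

Step 1
Reactants: 1 phloroglucinol
Product: 2 3,5‑bis(methoxymethoxy)phenol
Conditions: MOMCl (2.0 equiv), i‑Pr2NEt, DMF, 0 °C to rt; chromatography
Reagents that add atoms: chloromethyl methyl ether, COCCl
Why: O‑alkylation of three equivalent phenols; two equivalents should make the bis‑ether the main component of a statistical mixture, separable because each free hydroxyl changes polarity strongly.

Step 2
Reactants: 2 3,5‑bis(methoxymethoxy)phenol
Product: 3 [3,5‑bis(methoxymethoxy)phenoxy]tri(propan‑2‑yl)silane
Conditions: TIPSCl, imidazole, DMF, rt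
Reagents that add atoms: chlorotri(propan‑2‑yl)silane, CC(C)[Si](Cl)(C(C)C)C(C)C
Why: Standard silylation of a phenol; the bulky silyl ether masks the future O1, resists butyllithium and does not direct lithiation.

Step 3
Reactants: 3 [3,5‑bis(methoxymethoxy)phenoxy]tri(propan‑2‑yl)silane; 4 prenyl bromide
Product: 6 [3,5‑bis(methoxymethoxy)‑4‑prenylphenoxy]tri(propan‑2‑yl)silane, via aryllithium 5 (not isolated)
Conditions: n‑BuLi, THF, 0 °C; then CuI (10 mol %), 4, −78 °C to rt
Reagents that add atoms: none
Why: Directed ortho‑metalation removes the hydrogen between the two MOM ethers (double chelation; the positions next to the silyl ether are shielded), and the copper‑assisted aryl nucleophile displaces bromide at the primary carbon (SN2) to give the linear prenyl group.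

Step 4
Reactants: 6 [3,5‑bis(methoxymethoxy)‑4‑prenylphenoxy]tri(propan‑2‑yl)silane
Product: 7 3,5‑bis(methoxymethoxy)‑4‑prenylphenol
Conditions: TBAF, THF, 0 °C; aq. NH4Cl
Reagents that add atoms: none
Why: Fluoride‑induced Si–O cleavage; MOM ethers and the alkene are inert to fluoride.

Step 5
Reactants: 8 5‑bromovanillin
Product: 9 3‑bromo‑4,5‑dihydroxybenzaldehyde
Conditions: AlCl3, pyridine, CH2Cl2, reflux; then aq. HCl
Reagents that add atoms: none
Why: Aryl methyl ether cleavage: aluminium chelated between the phenoxide and the neighbouring methoxy oxygen activates the methyl group for SN2 removal by pyridine, the classical conversion of vanillins into catechols; aldehyde and bromide are untouched.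

Step 6
Reactants: 9 3‑bromo‑4,5‑dihydroxybenzaldehyde
Product: 10 3‑bromo‑4,5‑bis(methoxymethoxy)benzaldehyde
Conditions: MOMCl (3 equiv), i‑Pr2NEt, CH2Cl2, 0 °C to rt
Reagents that add atoms: chloromethyl methyl ether, COCCl
Why: O‑alkylation of both catechol hydroxyls under amine base; aldehyde and aryl bromide tolerate the conditions.

Step 7
Reactants: 10 3‑bromo‑4,5‑bis(methoxymethoxy)benzaldehyde
Product: 11 3,4‑bis(methoxymethoxy)‑5‑prenylbenzaldehyde
Conditions: tributyl(prenyl)stannane, Pd(PPh3)4 (5 mol %), DMF, 95 °C
Reagents that add atoms: tributyl(3‑methylbut‑2‑en‑1‑yl)stannane, CCCC[Sn](CCCC)(CCCC)CC=C(C)C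
Why: Stille cross‑coupling: zerovalent palladium inserts into the C–Br bond, the allyl group is transferred from tin, and reductive elimination at the less hindered allyl terminus should give the linear prenyl arene; the aldehyde and MOM ethers are inert under these neutral conditions.

Step 8
Reactants: 11 3,4‑bis(methoxymethoxy)‑5‑prenylbenzaldehyde
Product: 12 3,4‑bis(methoxymethoxy)‑5‑prenylbenzoic acid
Conditions: NaClO2, NaH2PO4, 2‑methylbut‑2‑ene (20 equiv), t‑BuOH/H2O, 0 °C to rt
Reagents that add atoms: sodium chlorite, [Na+].[O-]Cl=O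
Why: Pinnick oxidation; chlorous acid oxidises only the aldehyde, the large excess of 2‑methylbut‑2‑ene takes up hypochlorous acid before it reaches the prenyl alkene or the electron‑rich ring, and the buffered pH spares the MOM ethers.

Step 9
Reactants: 12 3,4‑bis(methoxymethoxy)‑5‑prenylbenzoic acid; 7 3,5‑bis(methoxymethoxy)‑4‑prenylphenol
Product: 13 3,5‑bis(methoxymethoxy)‑4‑prenylphenyl 3,4‑bis(methoxymethoxy)‑5‑prenylbenzoate
Conditions: EDC·HCl, 4‑(dimethylamino)pyridine (20 mol %), CH2Cl2, 0 °C to rt
Reagents that add atoms: none
Why: Steglich esterification; carbodiimide activation and acyl transfer through the acylpyridinium ion acylate the phenol under neutral conditions.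

Step 10
Reactants: 13 3,5‑bis(methoxymethoxy)‑4‑prenylphenyl 3,4‑bis(methoxymethoxy)‑5‑prenylbenzoate
Product: 15 racemic [3,4‑bis(methoxymethoxy)‑5‑prenylphenyl][3,5‑bis(methoxymethoxy)‑4‑prenylphenoxy]methyl acetate, via diisobutylaluminium hemiacetal 14 (not isolated)
Conditions: DIBAL‑H, CH2Cl2, −78 °C; then pyridine, 4‑(dimethylamino)pyridine, Ac2O, −78 to −20 °C; Rochelle salt work‑up; Et3N‑deactivated silica or use crude
Reagents that add atoms: acetic anhydride, CC(=O)OC(C)=O
Why: Reductive acetylation of an ester: at −78 °C one hydride adds to the aryl ester, the tetrahedral aluminium hemiacetal should persist long enough to be O‑acetylated in the same flask, and the mixed acetal is formed as the racemate, which is all the next step needs.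

Step 11
Reactants: 15 racemic [3,4‑bis(methoxymethoxy)‑5‑prenylphenyl][3,5‑bis(methoxymethoxy)‑4‑prenylphenoxy]methyl acetate; 16 ketene diethyl acetal
Product: 17 (2S)‑4,4‑diethoxy‑5,7‑bis(methoxymethoxy)‑2‑[3,4‑bis(methoxymethoxy)‑5‑prenylphenyl]‑6‑prenylchromane
Conditions: HN[P(=NSO2CF3)(L)]2 (5 mol %, the one antipode that gives 17; L = 3,3'‑bis[3,5‑bis(trifluoromethyl)phenyl]‑1,1'‑binaphthalene‑2,2'‑diolate), 16 (3 equiv, slow addition), toluene/CH2Cl2, −78 °C; Et3N quench at −78 °C
Reagents that add atoms: none
Why: Proposed new method: the acid (free, or stored as the 1,1‑diethoxyethyl cation it forms with 16) removes acetate from either enantiomer of 15 and leaves one planar O‑aryl oxocarbenium ion O1=C2, stabilised by the para oxygen of ring B and held as a contact ion pair inside the chiral imidodiphosphorimidate anion, while the acetic acid set free is taken up by a second equivalent of 16 as ethyl acetate. Ketene acetal 16 then adds to C2 (bond C2–C3) and the resulting C4 diethoxycarbenium ion is captured by an ortho carbon of ring A in a 6‑exo‑trig Friedel–Crafts closure (bond C4–C4a), after which proton loss restores the arene and the acid; overall this is a stepwise cationic [4+2] of the oxadiene O1=C2/C8a=C4a with the ketene acetal. The closest known reaction types are the Lewis‑acid oxa‑Povarov annulation of aryl oxocarbenium ions with alkenes to chromans and the imidodiphosphorimidate‑controlled addition of silyl ketene acetals to oxocarbenium ions generated from alpha‑acetoxy ethers; neither has been run as an enantioselective annulation with a ketene dialkyl acetal. C2 is the only new stereocentre and is fixed in the C2–C3 bond formation: the counteranion must expose the Si face of C2 (priorities O1 > C1' > H), and because ionisation erases the configuration of 15 the step is stereoconvergent. The step needs chemoselective ionisation (only the benzylic acetate gives a doubly stabilised cation, whereas the MOM acetals would give primary ones), carbon–carbon bond formation by 16 in preference to any arene or prenyl alkene (16 is by far the strongest nucleophile present), and ring closure faster than loss of an ethyl group (O‑ethyl groups can leave only by slow SN2 at carbon, and the attacking ring A carbon is ortho, ortho and para to three ether oxygens). Regiochemistry needs no control, because the two ortho carbons of ring A are equivalent by symmetry and either gives the 6‑prenyl skeleton.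

Step 12
Reactants: 17 (2S)‑4,4‑diethoxy‑5,7‑bis(methoxymethoxy)‑2‑[3,4‑bis(methoxymethoxy)‑5‑prenylphenyl]‑6‑prenylchromane
Product: 19 (2S)‑5,7‑dihydroxy‑2‑(3,4‑dihydroxy‑5‑prenylphenyl)‑6‑prenylchroman‑4‑one, via tetrakis(methoxymethyl) flavanone 18 (not isolated)
Conditions: 3 M aq. HCl/MeOH (1:5), 45 °C, argon, monitored and stopped at completion
Reagents that add atoms: water, O
Why: Acid‑catalysed hydrolysis: the benzylic ketal should give ketone 18 within minutes, then the four MOM acetals are transferred to methanol; this type of MOM removal is standard for prenylated flavanones, and at this temperature acid should neither open ring C (C2 is not touched) nor add the phenols across the prenyl alkenes to a significant extent.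

## Compound list

1 | phloroglucinol (benzene‑1,3,5‑triol) | Oc1cc(O)cc(O)c1 | starting material
2 | 3,5‑bis(methoxymethoxy)phenol | COCOc1cc(O)cc(OCOC)c1 | intermediate
3 | [3,5‑bis(methoxymethoxy)phenoxy]tri(propan‑2‑yl)silane | COCOc1cc(OCOC)cc(O[Si](C(C)C)(C(C)C)C(C)C)c1 | intermediate
4 | prenyl bromide (1‑bromo‑3‑methylbut‑2‑ene) | CC(C)=CCBr | starting material
5 | {2,6‑bis(methoxymethoxy)‑4‑[tri(propan‑2‑yl)silyloxy]phenyl}lithium (formed in the flask, not isolated) | [Li]c1c(OCOC)cc(O[Si](C(C)C)(C(C)C)C(C)C)cc1OCOC | intermediate
6 | [3,5‑bis(methoxymethoxy)‑4‑(3‑methylbut‑2‑en‑1‑yl)phenoxy]tri(propan‑2‑yl)silane | CC(C)=CCc1c(OCOC)cc(O[Si](C(C)C)(C(C)C)C(C)C)cc1OCOC | intermediate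
7 | 3,5‑bis(methoxymethoxy)‑4‑(3‑methylbut‑2‑en‑1‑yl)phenol | CC(C)=CCc1c(OCOC)cc(O)cc1OCOC | intermediate
8 | 5‑bromovanillin (3‑bromo‑4‑hydroxy‑5‑methoxybenzaldehyde) | COc1cc(C=O)cc(Br)c1O | starting material
9 | 3‑bromo‑4,5‑dihydroxybenzaldehyde | O=Cc1cc(O)c(O)c(Br)c1 | intermediate
10 | 3‑bromo‑4,5‑bis(methoxymethoxy)benzaldehyde | COCOc1cc(C=O)cc(Br)c1OCOC | intermediate
11 | 3,4‑bis(methoxymethoxy)‑5‑(3‑methylbut‑2‑en‑1‑yl)benzaldehyde | COCOc1cc(C=O)cc(CC=C(C)C)c1OCOC | intermediate
12 | 3,4‑bis(methoxymethoxy)‑5‑(3‑methylbut‑2‑en‑1‑yl)benzoic acid | COCOc1cc(C(=O)O)cc(CC=C(C)C)c1OCOC | intermediate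
13 | 3,5‑bis(methoxymethoxy)‑4‑(3‑methylbut‑2‑en‑1‑yl)phenyl 3,4‑bis(methoxymethoxy)‑5‑(3‑methylbut‑2‑en‑1‑yl)benzoate | CC(C)=CCc1cc(C(=O)Oc2cc(OCOC)c(CC=C(C)C)c(OCOC)c2)cc(OCOC)c1OCOC | intermediate
14 | racemic diisobutylaluminium hemiacetal of 13, Ar(B)–CH(OAl(i‑Bu)2)–O–Ar(A) (formed in the flask, not isolated) | CC(C)=CCc1cc(C(O[Al](CC(C)C)CC(C)C)Oc2cc(OCOC)c(CC=C(C)C)c(OCOC)c2)cc(OCOC)c1OCOC | intermediate
15 | racemic [3,4‑bis(methoxymethoxy)‑5‑(3‑methylbut‑2‑en‑1‑yl)phenyl][3,5‑bis(methoxymethoxy)‑4‑(3‑methylbut‑2‑en‑1‑yl)phenoxy]methyl acetate | CC(=O)OC(Oc1cc(OCOC)c(CC=C(C)C)c(OCOC)c1)c1cc(CC=C(C)C)c(OCOC)c(OCOC)c1 | intermediate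
16 | ketene diethyl acetal (1,1‑diethoxyethene) | C=C(OCC)OCC | starting material
17 | (2S)‑4,4‑diethoxy‑5,7‑bis(methoxymethoxy)‑2‑[3,4‑bis(methoxymethoxy)‑5‑(3‑methylbut‑2‑en‑1‑yl)phenyl]‑6‑(3‑methylbut‑2‑en‑1‑yl)chromane | CC(C)=CCc1cc([C@@H]2CC(OCC)(OCC)c3c(cc(OCOC)c(CC=C(C)C)c3OCOC)O2)cc(OCOC)c1OCOC | intermediate
18 | (2S)‑5,7‑bis(methoxymethoxy)‑2‑[3,4‑bis(methoxymethoxy)‑5‑(3‑methylbut‑2‑en‑1‑yl)phenyl]‑6‑(3‑methylbut‑2‑en‑1‑yl)chroman‑4‑one (formed in the flask, not isolated) | CC(C)=CCc1cc([C@@H]2CC(=O)c3c(cc(OCOC)c(CC=C(C)C)c3OCOC)O2)cc(OCOC)c1OCOC | intermediate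
19 | (2S)‑5,7‑dihydroxy‑2‑[3,4‑dihydroxy‑5‑(3‑methylbut‑2‑en‑1‑yl)phenyl]‑6‑(3‑methylbut‑2‑en‑1‑yl)chroman‑4‑one | CC(C)=CCc1cc([C@@H]2CC(=O)c3c(cc(O)c(CC=C(C)C)c3O)O2)cc(O)c1O | target

## Step count and risks

Total: 12 steps. Longest linear sequence: 8 steps (steps 5–12 from 5‑bromovanillin; the ring A branch, steps 1–4 and then 9–12, is equally long).

**Step 11 (key step, proposed new method).** Four things are most likely to go wrong:
- The C4 diethoxycarbenium ion may lose an ethyl group to acetate or acetic acid before ring A attacks, which ends in an open‑chain ester.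
- The ring A oxygen may be expelled from C2 after the first bond is formed, which cleaves the molecule.
- The acid may oligomerise the ketene acetal and starve the cycle.
- The acyclic oxocarbenium ion may be bound in more than one geometry, which gives poor facial selectivity.

The fallback uses known chemistry and runs from silyl ether 6 and aldehyde 11 to ketone 18. Directed ortho‑lithiation of 6 (s‑BuLi, TMEDA, THF, −78 °C) at the carbon between the silyl ether and a MOM ether gives [2,4‑bis(methoxymethoxy)‑3‑prenyl‑6‑(triisopropylsilyloxy)phenyl]lithium F1. N‑methoxy‑N‑methylacetamide acylates it to the silyloxy acetophenone F2, and TBAF buffered with AcOH frees the hydroxyacetophenone F3, whose free hydroxyl lies next to the ring hydrogen. Claisen–Schmidt condensation of F3 with 11 (KOH, EtOH, rt) gives the (E)‑2'‑hydroxychalcone F4, and NaOAc in refluxing EtOH closes it by oxa‑Michael addition to the racemic tetrakis‑MOM flavanone F5, again only with the 6‑prenyl arrangement. Asymmetric transfer hydrogenation with Cp*RhCl(TsDPEN) (TsDPEN = N‑tosyl‑1,2‑diphenylethane‑1,2‑diamine; the antipode that reduces the 2R ketone) in HCO2H/Et3N/EtOAc resolves F5 kinetically: the 2R enantiomer is reduced to the (2R,4R)‑cis‑flavan‑4‑ol F6 and removed by chromatography, and the unreacted (S)‑ketone is 18, which enters step 12. At most half of F5 can be recovered as 18.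

**Step 10.** The aluminium hemiacetal may collapse before it is acetylated, because an aryloxide is a far better leaving group than the alkoxides for which the method is routine; the consequence would be over‑reduction. The product may also ionise on silica and hydrolyse. The fallback builds the acetal at the aldehyde oxidation level and runs from aldehyde 11 and phenol 7 to 15. Acetyl chloride adds to 11 under nucleophilic catalysis (catalytic pyridine, CH2Cl2, 0 °C, no Lewis acid, so the MOM acetals are spared) to give racemic chloro[3,4‑bis(methoxymethoxy)‑5‑prenylphenyl]methyl acetate F7. Without isolation, F7 alkylates 7 in the presence of Cs2CO3 in DMF at 0 °C, the acyloxyalkylation of a phenoxide known from acyloxyalkyl ether prodrugs, and gives 15.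

**Step 12.** As the MOM groups fall, the liberated phenols next to each prenyl group may add across the alkene under protic acid (chroman formation). Long heating may also open ring C reversibly and erode the configuration at C2. The fallback separates the two tasks and avoids protic acid for the deprotection; it runs from 17 to 19. PPTS in acetone/water at rt hydrolyses only the ketal, and 18 is isolated. TMSOTf with 2,2'‑bipyridyl in CH2Cl2 at 0 °C then converts the four aryl MOM ethers into the tetrakis(trimethylsilyl) ether F8, which water cleaves at rt to 19.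

**Step 7.** Allyl transposition in the allylpalladium intermediate may give the branched 1,1‑dimethylallyl isomer, and protodebromination may compete. The fallback replaces palladium by a polar SN2 alkylation and runs from bromide 10 to aldehyde 11. Trimethyl orthoformate in MeOH with catalytic PPTS gives the dimethyl acetal F9. Bromine–lithium exchange (n‑BuLi, THF, −78 °C) gives the aryllithium F10, which with CuBr·SMe2 (10 mol %) and prenyl bromide 4 gives the prenylated acetal F11. PPTS in acetone/water releases 11.

## Further compounds

F1 | step 11 | {2,4‑bis(methoxymethoxy)‑3‑(3‑methylbut‑2‑en‑1‑yl)‑6‑[tri(propan‑2‑yl)silyloxy]phenyl}lithium | [Li]c1c(O[Si](C(C)C)(C(C)C)C(C)C)cc(OCOC)c(CC=C(C)C)c1OCOC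
F2 | step 11 | 1‑{2,4‑bis(methoxymethoxy)‑3‑(3‑methylbut‑2‑en‑1‑yl)‑6‑[tri(propan‑2‑yl)silyloxy]phenyl}ethan‑1‑one | CC(=O)c1c(O[Si](C(C)C)(C(C)C)C(C)C)cc(OCOC)c(CC=C(C)C)c1OCOC
F3 | step 11 | 1‑[6‑hydroxy‑2,4‑bis(methoxymethoxy)‑3‑(3‑methylbut‑2‑en‑1‑yl)phenyl]ethan‑1‑one | CC(=O)c1c(O)cc(OCOC)c(CC=C(C)C)c1OCOC
F4 | step 11 | (E)‑1‑[6‑hydroxy‑2,4‑bis(methoxymethoxy)‑3‑(3‑methylbut‑2‑en‑1‑yl)phenyl]‑3‑[3,4‑bis(methoxymethoxy)‑5‑(3‑methylbut‑2‑en‑1‑yl)phenyl]prop‑2‑en‑1‑one | CC(C)=CCc1cc(/C=C/C(=O)c2c(O)cc(OCOC)c(CC=C(C)C)c2OCOC)cc(OCOC)c1OCOC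
F5 | step 11 | racemic 5,7‑bis(methoxymethoxy)‑2‑[3,4‑bis(methoxymethoxy)‑5‑(3‑methylbut‑2‑en‑1‑yl)phenyl]‑6‑(3‑methylbut‑2‑en‑1‑yl)chroman‑4‑one | CC(C)=CCc1cc(C2CC(=O)c3c(cc(OCOC)c(CC=C(C)C)c3OCOC)O2)cc(OCOC)c1OCOC
F6 | step 11 | (2R,4R)‑5,7‑bis(methoxymethoxy)‑2‑[3,4‑bis(methoxymethoxy)‑5‑(3‑methylbut‑2‑en‑1‑yl)phenyl]‑6‑(3‑methylbut‑2‑en‑1‑yl)chroman‑4‑ol | CC(C)=CCc1cc([C@H]2C[C@@H](O)c3c(cc(OCOC)c(CC=C(C)C)c3OCOC)O2)cc(OCOC)c1OCOC
F7 | step 10 | racemic chloro[3,4‑bis(methoxymethoxy)‑5‑(3‑methylbut‑2‑en‑1‑yl)phenyl]methyl acetate | CC(=O)OC(Cl)c1cc(CC=C(C)C)c(OCOC)c(OCOC)c1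
F8 | step 12 | (2S)‑5,7‑bis(trimethylsilyloxy)‑2‑[3,4‑bis(trimethylsilyloxy)‑5‑(3‑methylbut‑2‑en‑1‑yl)phenyl]‑6‑(3‑methylbut‑2‑en‑1‑yl)chroman‑4‑one | CC(C)=CCc1cc([C@@H]2CC(=O)c3c(cc(O[Si](C)(C)C)c(CC=C(C)C)c3O[Si](C)(C)C)O2)cc(O[Si](C)(C)C)c1O[Si](C)(C)C
F9 | step 7 | 1‑bromo‑5‑(dimethoxymethyl)‑2,3‑bis(methoxymethoxy)benzene | COCOc1cc(C(OC)OC)cc(Br)c1OCOC
F10 | step 7 | [5‑(dimethoxymethyl)‑2,3‑bis(methoxymethoxy)phenyl]lithium | [Li]c1cc(C(OC)OC)cc(OCOC)c1OCOC
F11 | step 7 | 5‑(dimethoxymethyl)‑1,2‑bis(methoxymethoxy)‑3‑(3‑methylbut‑2‑en‑1‑yl)benzene | COCOc1cc(C(OC)OC)cc(CC=C(C)C)c1OCOC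
A1 | alternative 1 | (2S)‑7‑(methoxymethoxy)‑2‑[3‑(methoxymethoxy)‑4‑(2‑methylbut‑3‑en‑2‑yloxy)phenyl]‑5‑(2‑methylbut‑3‑en‑2‑yloxy)chroman‑4‑one | C=CC(C)(C)Oc1ccc([C@@H]2CC(=O)c3c(OC(C)(C)C=C)cc(OCOC)cc3O2)cc1OCOC
A2 | alternative 1 | (2S)‑5‑hydroxy‑2‑[4‑hydroxy‑3‑(methoxymethoxy)‑5‑(3‑methylbut‑2‑en‑1‑yl)phenyl]‑7‑(methoxymethoxy)‑6‑(3‑methylbut‑2‑en‑1‑yl)chroman‑4‑one | CC(C)=CCc1cc([C@@H]2CC(=O)c3c(O)c(CC=C(C)C)c(OCOC)cc3O2)cc(OCOC)c1O
A3 | alternative 2 | 2‑diazo‑1‑{2‑[3,4‑bis(tert‑butyldimethylsilyloxy)‑5‑(3‑methylbut‑2‑en‑1‑yl)benzyloxy]‑4,6‑bis(tert‑butyldimethylsilyloxy)‑5‑(3‑methylbut‑2‑en‑1‑yl)phenyl}ethan‑1‑one | [N-]=[N+]=CC(=O)c1c(OCc2cc(CC=C(C)C)c(O[Si](C)(C)C(C)(C)C)c(O[Si](C)(C)C(C)(C)C)c2)cc(O[Si](C)(C)C(C)(C)C)c(CC=C(C)C)c1O[Si](C)(C)C(C)(C)C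
A4 | alternative 2 | (2S)‑5,7‑bis(tert‑butyldimethylsilyloxy)‑2‑[3,4‑bis(tert‑butyldimethylsilyloxy)‑5‑(3‑methylbut‑2‑en‑1‑yl)phenyl]‑6‑(3‑methylbut‑2‑en‑1‑yl)chroman‑4‑one | CC(C)=CCc1cc([C@@H]2CC(=O)c3c(cc(O[Si](C)(C)C(C)(C)C)c(CC=C(C)C)c3O[Si](C)(C)C(C)(C)C)O2)cc(O[Si](C)(C)C(C)(C)C)c1O[Si](C)(C)C(C)(C)C
A5 | alternative 3 | (2S)‑6‑(2‑diazoacetyl)‑2‑[3,4‑bis(methoxymethoxy)‑5‑(3‑methylbut‑2‑en‑1‑yl)phenyl]‑2,3‑dihydro‑4H‑pyran‑4‑one | [N-]=[N+]=CC(=O)C1=CC(=O)C[C@@H](c2cc(CC=C(C)C)c(OCOC)c(OCOC)c2)O1
A6 | alternative 3 | [(5‑methylhex‑4‑en‑1‑yn‑1‑yl)oxy]tri(propan‑2‑yl)silane | CC(C)=CCC#CO[Si](C(C)C)(C(C)C)C(C)C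
A7 | alternative 3 | (2S)‑5‑hydroxy‑2‑[3,4‑bis(methoxymethoxy)‑5‑(3‑methylbut‑2‑en‑1‑yl)phenyl]‑6‑(3‑methylbut‑2‑en‑1‑yl)‑7‑[tri(propan‑2‑yl)silyloxy]chroman‑4‑one | CC(C)=CCc1cc([C@@H]2CC(=O)c3c(cc(O[Si](C(C)C)(C(C)C)C(C)C)c(CC=C(C)C)c3O)O2)cc(OCOC)c1OCOC
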